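**Retrosynthetic overview**

1. The target is read as (2S)-4',7-dihydroxyflavan-(4β→8)-epiafzelechin-(4β→8)-epiafzelechin (units 1, 2, 3). The strategy rests on C4 of unit 2: the methine of pyran ring C that joins C4a of ring A of unit 2 to C8 of ring A of unit 3 and stands next to the oxygen-bearing C3.
2. Key disconnection: C3–C4 and O1–C2 of unit 2. The enamine of benzyloxyacetaldehyde adds to an o-quinone methide that spans ring A of unit 2 and C8 of unit 3, and the phenol closes the lactol. The methide comes from a diarylmethanol made from 8-lithiated benzylated epiafzelechin and a protected salicylaldehyde.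
3. Later disconnections: the C2–aryl bond of unit 2 (aryl transfer to the C2 oxocarbenium ion), then the bond from C4 of unit 1 to C8 of unit 2 (flavan-4-yl cation from the 4-acetate derived from liquiritigenin), then global debenzylation.
4. Ring order: the rings of unit 3 arrive with (−)-epiafzelechin and ring A of unit 2 with 2,4,6-trihydroxybenzaldehyde. Pyran ring C of unit 2 is the only ring closed (step 8). Ring B of unit 2 is attached in step 11 and the rings of unit 1 arrive intact in step 15.

Key step: step 8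

Remark: the (S)-configured prolinol catalyst is chosen on the assumption that the methide adds to the enamine face remote from the diphenyl(silyloxy)methyl group, as other Michael acceptors do; this predicts the 3R centre.

**Route**

Step 1
Reactants: 1 (−)-epiafzelechin
Product: 2 5,7,4'-tri-O-benzyl-(−)-epiafzelechin, (2R,3R)-5,7-bis(benzyloxy)-2-[4-(benzyloxy)phenyl]chroman-3-ol
Conditions: BnBr (3.3 equiv), K2CO3 (3.5 equiv), DMF, 0 °C → rt
Reagents that add atoms: benzyl bromide, BrCc1ccccc1
Why: Williamson etherification of the three phenoxides; K2CO3 does not deprotonate the secondary 3-OH, and C2 and C3 are untouched.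

Step 2
Reactants: 2 5,7,4'-tri-O-benzyl-(−)-epiafzelechin
Product: 3 3,5,7,4'-tetra-O-benzyl-(−)-epiafzelechin, (2R,3R)-3,5,7-tris(benzyloxy)-2-[4-(benzyloxy)phenyl]chromane
Conditions: NaH (1.3 equiv), BnBr (1.3 equiv), n-Bu4NI (cat.), THF/DMF, 0 °C → rt
Reagents that add atoms: benzyl bromide, BrCc1ccccc1
Why: Williamson etherification of the sodium alkoxide at O3, which removes the last acidic proton before the aryllithium chemistry of step 6.

Step 3
Reactants: 3 3,5,7,4'-tetra-O-benzyl-(−)-epiafzelechin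
Product: 4 8-bromo-3,5,7,4'-tetra-O-benzyl-(−)-epiafzelechin
Conditions: NBS (1.0 equiv), CH2Cl2, −78 → 0 °C
Reagents that add atoms: N-bromosuccinimide, O=C1CCC(=O)N1Br
Why: electrophilic aromatic bromination of the phloroglucinol-type ring A, which in 5,7-di-O-benzylflavans should take place at C8 (next to O1) in preference to the more crowded C6 and to ring B.

Step 4
Reactants: 5 2,4,6-trihydroxybenzaldehyde
Product: 6 2,4-bis(benzyloxy)-6-hydroxybenzaldehyde
Conditions: BnBr (2.05 equiv), K2CO3 (2.1 equiv), DMF, 0 °C → rt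
Reagents that add atoms: benzyl bromide, BrCc1ccccc1
Why: Williamson etherification of the para hydroxyl and of one ortho hydroxyl; the second ortho hydroxyl is held by the hydrogen bond to the formyl oxygen and should remain free.

Step 5
Reactants: 6 2,4-bis(benzyloxy)-6-hydroxybenzaldehyde
Product: 7 2-(allyloxy)-4,6-bis(benzyloxy)benzaldehyde
Conditions: allyl bromide (1.5 equiv), K2CO3 (2 equiv), DMF, 50 °C
Reagents that add atoms: allyl bromide, C=CCBr
Why: Williamson etherification under more forcing conditions caps the chelated hydroxyl as an allyl ether, which is inert to aryllithium and can be removed later without acid.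

Step 6
Reactants: 4 8-bromo-3,5,7,4'-tetra-O-benzyl-(−)-epiafzelechin; 7 2-(allyloxy)-4,6-bis(benzyloxy)benzaldehyde
Product: 9 [2-(allyloxy)-4,6-bis(benzyloxy)phenyl](3,5,7,4'-tetra-O-benzyl-epiafzelechin-8-yl)methanol (both carbinol epimers), via 8-lithio-tetra-O-benzyl-epiafzelechin 8 (not isolated)
Conditions: n-butyllithium (1.05 equiv), THF, −78 °C; then 7 (1.2 equiv), −78 → −20 °C; H2O
Reagents that add atoms: none
Why: bromine–lithium exchange at C8 followed by 1,2-addition of the aryllithium to the aldehyde; the carbinol centre forms as both epimers, which does not matter because it becomes the trigonal methide carbon in step 8.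

Step 7
Reactants: 9 [2-(allyloxy)-4,6-bis(benzyloxy)phenyl](3,5,7,4'-tetra-O-benzyl-epiafzelechin-8-yl)methanol
Product: 10 [2,4-bis(benzyloxy)-6-hydroxyphenyl](3,5,7,4'-tetra-O-benzyl-epiafzelechin-8-yl)methanol (carbinol epimers)
Conditions: Pd(PPh3)4 (5 mol %), morpholine (5 equiv), THF, rt; filtration through Et3N-deactivated silica, used at once
Reagents that add atoms: none
Why: Tsuji–Trost-type deallylation, in which zerovalent palladium ionises the aryl allyl ether and morpholine takes up the allyl fragment, so the phenol is freed under neutral conditions that should not ionise the acid-labile diarylmethanol.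

Step 8
Reactants: 10 [2,4-bis(benzyloxy)-6-hydroxyphenyl](3,5,7,4'-tetra-O-benzyl-epiafzelechin-8-yl)methanol; 11 benzyloxyacetaldehyde
Product: 14 (3R,4R)-3,5,7-tris(benzyloxy)-4-(3,5,7,4'-tetra-O-benzyl-epiafzelechin-8-yl)chroman-2-ol (3,4-trans lactol of unit 2; C2 anomers), via ortho-quinone methide 12 (not isolated), via open-chain phenol aldehyde 13 (not isolated)
Conditions: 11 (3 equiv, slow addition), (S)-α,α-diphenylprolinol trimethylsilyl ether (20 mol %), PhCO2H (20 mol %), CH2Cl2, 0 °C → rt
Reagents that add atoms: none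
Why: Benzoic acid should promote loss of water from 10 to give the o-quinone methide 12, which the trioxygenated ring of unit 3 stabilises, while the prolinol ether condenses with 11 to the E-enamine; the enamine α-carbon adds to the methide carbon (C3–C4 bond), ring A rearomatises to the phenol, and hydrolysis of the iminium ion releases aldehyde 13 and the catalyst. The closest known reaction type is the secondary-amine-catalysed Michael addition and hemiacetalisation of aldehydes with o-quinone methides generated in situ from o-hydroxybenzhydrols, which gives trans-3,4-disubstituted chroman-2-ols and is related to enamine alkylation by stabilised benzhydryl cations. Pyran ring C of unit 2 then closes by reversible 6-exo-trig attack of the phenol oxygen on the aldehyde carbon (O1–C2); C2 forms as an anomeric mixture and is made trigonal again in step 11. C3 is set by the catalyst, whose diphenyl(trimethylsilyloxy)methyl group blocks one enamine face so that the methide should add to the open face (3R); C4 is set by the relative orientation of enamine and methide in the compact open transition state, which should give the 3,4-trans (4R, 4β-aryl) relationship usual for this reaction type. The step needs reagent control over the remote C2 and C3 centres of unit 3 and carbon–carbon bond formation in preference to capture of the methide by the amine, by water or by the electron-rich arene rings. The distance of the unit 3 centres from the methide carbon, the reversibility of heteroatom addition to so stabilised a methide, and the much higher nucleophilicity of the enamine compared with the benzylated arenes should secure this.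

Step 9
Reactants: 14 3,4-trans lactol of unit 2
Product: 15 (3R,4R)-3,5,7-tris(benzyloxy)-4-(3,5,7,4'-tetra-O-benzyl-epiafzelechin-8-yl)chroman-2-yl acetate (C2 anomers)
Conditions: Ac2O (3 equiv), pyridine (5 equiv), DMAP (cat.), CH2Cl2, 0 °C
Reagents that add atoms: acetic anhydride, CC(=O)OC(C)=O
Why: O-acylation of the anomeric hydroxyl (nucleophilic acyl substitution) turns the lactol into a leaving group at C2; C3 and C4 are not touched and the anomers are carried on together.

Step 10
Reactants: 16 4-benzyloxyphenylboronic acid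
Product: 17 potassium (4-benzyloxyphenyl)trifluoroborate
Conditions: KHF2 (3 equiv), MeOH/H2O, rt
Reagents that add atoms: potassium hydrogen difluoride, F.[F-].[K+]
Why: ligand exchange at boron with bifluoride gives the stable trifluoroborate salt, the form used for aryl transfer to oxocarbenium ions.

Step 11
Reactants: 15 lactol acetate of unit 2; 17 potassium (4-benzyloxyphenyl)trifluoroborate
Product: 20 3,5,7,4'-tetra-O-benzyl-epiafzelechin-(4β→8)-3,5,7,4'-tetra-O-benzyl-epiafzelechin, via (4-benzyloxyphenyl)difluoroborane 18 (not isolated), via chroman-2-ylium ion 19 (not isolated)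
Conditions: 17 (3 equiv), BF3·OEt2 (3 equiv), CH2Cl2/MeCN, −20 °C → rt; aqueous work-up
Reagents that add atoms: none
Why: BF3·OEt2 abstracts fluoride from 17 to give difluoroborane 18 and ionises the anomeric acetate to oxocarbenium ion 19, to which the aryl group is transferred (Lewis-acid coupling of organotrifluoroborates with acetals through oxocarbenium ions); the aryl group should enter trans to the bulky C4 aryl group of unit 3 and cis to the 3-benzyloxy group, the 1,2-cis/1,3-trans preference of six-membered oxocarbenium ions, which sets C2 as 2R (2,3-cis-3,4-trans).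

Step 12
Reactants: 21 (2S)-liquiritigenin
Product: 22 7,4'-di-O-benzyl-(2S)-liquiritigenin, (2S)-7-(benzyloxy)-2-[4-(benzyloxy)phenyl]chroman-4-one
Conditions: BnOH (2.4 equiv), PPh3 (2.4 equiv), DIAD (2.4 equiv), THF, 0 °C → rt
Reagents that add atoms: benzyl alcohol, OCc1ccccc1
Why: Mitsunobu etherification of both phenols under near-neutral conditions, chosen because carbonate bases can open flavanones to chalcones and would racemise C2.

Step 13
Reactants: 22 7,4'-di-O-benzyl-(2S)-liquiritigenin
Product: 23 (2S,4S)-7-(benzyloxy)-2-[4-(benzyloxy)phenyl]chroman-4-ol (2,4-cis alcohol expected as main epimer)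
Conditions: NaBH4 (1 equiv), THF/MeOH, 0 °C
Reagents that add atoms: none
Why: hydride reduction of the aryl ketone, with axial delivery expected to give mainly the 2,4-cis alcohol (4S); the configuration at C4 is of no consequence because this centre is ionised in step 15.

Step 14
Reactants: 23 (2S,4S)-7-(benzyloxy)-2-[4-(benzyloxy)phenyl]chroman-4-ol
Product: 24 (2S,4S)-7-(benzyloxy)-2-[4-(benzyloxy)phenyl]chroman-4-yl acetate
Conditions: Ac2O (1.5 equiv), pyridine (3 equiv), DMAP (cat.), CH2Cl2, 0 °C; aqueous NaHCO3 work-up, used without chromatography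
Reagents that add atoms: acetic anhydride, CC(=O)OC(C)=O
Why: DMAP-catalysed O-acylation (nucleophilic acyl substitution) turns the benzylic hydroxyl into an acetate leaving group, so that the ionisation of step 15 releases acetic acid and no water that would hydrolyse the silyl triflate; C2 is untouched and C4 keeps its configuration.

Step 15
Reactants: 20 octa-O-benzyl dimer of units 2 and 3; 24 (2S,4S)-7-(benzyloxy)-2-[4-(benzyloxy)phenyl]chroman-4-yl acetate
Product: 26 deca-O-benzyl ether of the target trimer, via flavan-4-yl cation 25 (not isolated)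
Conditions: TMSOTf (0.2 equiv), 4 Å MS, CH2Cl2, −78 → −40 °C, 24 (1.2 equiv) added slowly; Et3N quench
Reagents that add atoms: none
Why: TMSOTf ionises the benzylic acetate to the 7-alkoxy-stabilised cation 25, which should alkylate C8 of the upper unit (unit 2), the most reactive free position of a benzylated flavan-3-ol dimer, in a Friedel–Crafts reaction of the kind used to extend benzylated proanthocyanidins with 4-acetoxyflavans; attack along the pseudoaxial trajectory anti to the equatorial 2-aryl group should give the 2,4-trans (4R, 4β) bond of unit 1.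

Step 16
Reactants: 26 deca-O-benzyl ether of the target trimer
Product: 27 CNP0257624.1, (2S)-4',7-dihydroxyflavan-(4β→8)-epiafzelechin-(4β→8)-epiafzelechin
Conditions: H2 (1 atm), Pd(OH)2/C, THF/MeOH/H2O, rt
Reagents that add atoms: none
Why: catalytic hydrogenolysis of the ten benzyl ethers; no stereocentre is affected and the interflavan bonds and pyran rings should survive these neutral conditions.

**Compound list**

1 | (−)-epiafzelechin, (2R,3R) | Oc1cc(O)c2c(c1)O[C@H](c1ccc(O)cc1)[C@H](O)C2 | starting material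
2 | 5,7,4'-tri-O-benzyl-(−)-epiafzelechin | O(Cc9ccccc9)c1cc(OCc9ccccc9)c2c(c1)O[C@H](c1ccc(OCc9ccccc9)cc1)[C@H](O)C2 | intermediate
3 | 3,5,7,4'-tetra-O-benzyl-(−)-epiafzelechin | O(Cc9ccccc9)c1cc(OCc9ccccc9)c2c(c1)O[C@H](c1ccc(OCc9ccccc9)cc1)[C@H](OCc9ccccc9)C2 | intermediate
4 | 8-bromo-3,5,7,4'-tetra-O-benzyl-(−)-epiafzelechin | O(Cc9ccccc9)c1cc(OCc9ccccc9)c2c(c1Br)O[C@H](c1ccc(OCc9ccccc9)cc1)[C@H](OCc9ccccc9)C2 | intermediate
5 | 2,4,6-trihydroxybenzaldehyde | O=Cc1c(O)cc(O)cc1O | starting material
6 | 2,4-bis(benzyloxy)-6-hydroxybenzaldehyde | O=Cc1c(O)cc(OCc9ccccc9)cc1OCc9ccccc9 | intermediate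
7 | 2-(allyloxy)-4,6-bis(benzyloxy)benzaldehyde | O=Cc1c(OCC=C)cc(OCc9ccccc9)cc1OCc9ccccc9 | intermediate
8 | 8-lithio-3,5,7,4'-tetra-O-benzyl-epiafzelechin (not isolated) | [Li]c1c(OCc9ccccc9)cc(OCc9ccccc9)c2c1O[C@H](c1ccc(OCc9ccccc9)cc1)[C@H](OCc9ccccc9)C2 | intermediate
9 | [2-(allyloxy)-4,6-bis(benzyloxy)phenyl](3,5,7,4'-tetra-O-benzyl-epiafzelechin-8-yl)methanol, carbinol epimers | OC(c1c(OCC=C)cc(OCc9ccccc9)cc1OCc9ccccc9)c1c(OCc9ccccc9)cc(OCc9ccccc9)c2c1O[C@H](c1ccc(OCc9ccccc9)cc1)[C@H](OCc9ccccc9)C2 | intermediate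
10 | [2,4-bis(benzyloxy)-6-hydroxyphenyl](3,5,7,4'-tetra-O-benzyl-epiafzelechin-8-yl)methanol, carbinol epimers | OC(c1c(O)cc(OCc9ccccc9)cc1OCc9ccccc9)c1c(OCc9ccccc9)cc(OCc9ccccc9)c2c1O[C@H](c1ccc(OCc9ccccc9)cc1)[C@H](OCc9ccccc9)C2 | intermediate
11 | benzyloxyacetaldehyde | O=CCOCc1ccccc1 | starting material
12 | 3,5-bis(benzyloxy)-6-[(3,5,7,4'-tetra-O-benzyl-epiafzelechin-8-yl)methylidene]cyclohexa-2,4-dien-1-one, o-quinone methide (not isolated) | O=C1C=C(OCc9ccccc9)C=C(OCc9ccccc9)C1=Cc1c(OCc9ccccc9)cc(OCc9ccccc9)c2c1O[C@H](c1ccc(OCc9ccccc9)cc1)[C@H](OCc9ccccc9)C2 | intermediate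
13 | (2R,3R)-2-(benzyloxy)-3-[2,4-bis(benzyloxy)-6-hydroxyphenyl]-3-(3,5,7,4'-tetra-O-benzyl-epiafzelechin-8-yl)propanal (not isolated) | O=C[C@H](OCc9ccccc9)[C@H](c1c(O)cc(OCc9ccccc9)cc1OCc9ccccc9)c1c(OCc9ccccc9)cc(OCc9ccccc9)c2c1O[C@H](c1ccc(OCc9ccccc9)cc1)[C@H](OCc9ccccc9)C2 | intermediate
14 | (3R,4R)-3,5,7-tris(benzyloxy)-4-(3,5,7,4'-tetra-O-benzyl-epiafzelechin-8-yl)chroman-2-ol, 3,4-trans, C2 anomers | c1c(OCc9ccccc9)cc(OCc9ccccc9)c2c1OC(O)[C@H](OCc9ccccc9)[C@H]2c1c(OCc9ccccc9)cc(OCc9ccccc9)c2c1O[C@H](c1ccc(OCc9ccccc9)cc1)[C@H](OCc9ccccc9)C2 | intermediate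
15 | 2-O-acetate of lactol 14, C2 anomers | c1c(OCc9ccccc9)cc(OCc9ccccc9)c2c1OC(OC(C)=O)[C@H](OCc9ccccc9)[C@H]2c1c(OCc9ccccc9)cc(OCc9ccccc9)c2c1O[C@H](c1ccc(OCc9ccccc9)cc1)[C@H](OCc9ccccc9)C2 | intermediate
16 | 4-benzyloxyphenylboronic acid | OB(O)c1ccc(OCc2ccccc2)cc1 | starting material
17 | potassium (4-benzyloxyphenyl)trifluoroborate | [K+].F[B-](F)(F)c1ccc(OCc2ccccc2)cc1 | intermediate
18 | (4-benzyloxyphenyl)difluoroborane (not isolated) | FB(F)c1ccc(OCc2ccccc2)cc1 | intermediate
19 | (3R,4S)-3,5,7-tris(benzyloxy)-4-(3,5,7,4'-tetra-O-benzyl-epiafzelechin-8-yl)chroman-2-ylium ion (not isolated) | c1c(OCc9ccccc9)cc(OCc9ccccc9)c2c1[O+]=C[C@H](OCc9ccccc9)[C@H]2c1c(OCc9ccccc9)cc(OCc9ccccc9)c2c1O[C@H](c1ccc(OCc9ccccc9)cc1)[C@H](OCc9ccccc9)C2 | intermediate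
20 | 3,5,7,4'-tetra-O-benzyl-epiafzelechin-(4β→8)-3,5,7,4'-tetra-O-benzyl-epiafzelechin; unit 2 is 2R,3R,4R (2,3-cis-3,4-trans) | c1c(OCc9ccccc9)cc(OCc9ccccc9)c2c1O[C@H](c1ccc(OCc9ccccc9)cc1)[C@H](OCc9ccccc9)[C@H]2c1c(OCc9ccccc9)cc(OCc9ccccc9)c2c1O[C@H](c1ccc(OCc9ccccc9)cc1)[C@H](OCc9ccccc9)C2 | intermediate
21 | (2S)-liquiritigenin | O=C1C[C@@H](c2ccc(O)cc2)Oc2cc(O)ccc21 | starting material
22 | (2S)-7-(benzyloxy)-2-[4-(benzyloxy)phenyl]chroman-4-one | O=C1C[C@@H](c2ccc(OCc9ccccc9)cc2)Oc2cc(OCc9ccccc9)ccc21 | intermediate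
23 | (2S,4S)-7-(benzyloxy)-2-[4-(benzyloxy)phenyl]chroman-4-ol, 2,4-cis | O[C@H]1C[C@@H](c2ccc(OCc9ccccc9)cc2)Oc2cc(OCc9ccccc9)ccc21 | intermediate
24 | (2S,4S)-7-(benzyloxy)-2-[4-(benzyloxy)phenyl]chroman-4-yl acetate, 2,4-cis | CC(=O)O[C@H]1C[C@@H](c2ccc(OCc9ccccc9)cc2)Oc2cc(OCc9ccccc9)ccc21 | intermediate
25 | (2S)-7-(benzyloxy)-2-[4-(benzyloxy)phenyl]chroman-4-ylium ion (not isolated) | [CH+]1C[C@@H](c2ccc(OCc9ccccc9)cc2)Oc2cc(OCc9ccccc9)ccc21 | intermediate
26 | deca-O-benzyl ether of the target: 7,4'-di-O-benzyl-(2S)-flavan-(4β→8)-tetra-O-benzyl-epiafzelechin-(4β→8)-tetra-O-benzyl-epiafzelechin | O(Cc9ccccc9)c1ccc([C@@H]2C[C@@H](c3c(OCc9ccccc9)cc(OCc9ccccc9)c4c3O[C@H](c3ccc(OCc9ccccc9)cc3)[C@H](OCc9ccccc9)[C@H]4c3c(OCc9ccccc9)cc(OCc9ccccc9)c4c3O[C@H](c3ccc(OCc9ccccc9)cc3)[C@H](OCc9ccccc9)C4)c3ccc(OCc9ccccc9)cc3O2)cc1 | intermediate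
27 | CNP0257624.1, (2S)-4',7-dihydroxyflavan-(4β→8)-epiafzelechin-(4β→8)-epiafzelechin; unit 1 2S,4R; unit 2 2R,3R,4S; unit 3 2R,3R | Oc1ccc([C@@H]2C[C@@H](c3c(O)cc(O)c4c3O[C@H](c3ccc(O)cc3)[C@H](O)[C@H]4c3c(O)cc(O)c4c3O[C@H](c3ccc(O)cc3)[C@H](O)C4)c3ccc(O)cc3O2)cc1 | target

**Step count**

Total: 16 steps. Longest linear sequence: 10 steps (steps 1, 2, 3, 6, 7, 8, 9, 11, 15, 16, from (−)-epiafzelechin).

**Steps most likely to fail**

Step 8. The enamine may fail to reach the methide carbon, which is flanked by four ortho substituents and strongly stabilised. It may also add with poor facial selectivity if the catalyst and the unit 3 centres are mismatched, and benzyloxyacetaldehyde may be consumed by self-aldol reaction. The fallback gives up the quinone methide construction and forms the C4–C8 bond by the classical cationic interflavan coupling. It sets out from 3. Oxidation of C4 of 3 with DDQ in CH2Cl2 in the presence of 2-ethoxyethanol should give 4β-(2-ethoxyethoxy)-3,5,7,4'-tetra-O-benzyl-epiafzelechin F1. Ionisation of this ether with TMSOTf at −78 °C in the presence of an excess of 3 should let C8 of 3 attack the C4 cation anti to the 3-benzyloxy group, which gives the 4β→8 dimer. The fallback comes back to the route at 20.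

Step 11. The C2 oxocarbenium ion may be captured by the electron-rich rings A of a second molecule faster than by the aryldifluoroborane, the aryl group may enter with poor facial selectivity, and the Lewis acid may cleave the 4→8 bond. The fallback builds the C2 centre in the open chain and closes the pyran ring by substitution. It sets out from 14. Addition of (4-benzyloxyphenyl)magnesium bromide to the open hydroxy aldehyde form of the lactol should give 1-[4-(benzyloxy)phenyl]-2-(benzyloxy)-3-[2,4-bis(benzyloxy)-6-hydroxyphenyl]-3-(tetra-O-benzyl-epiafzelechin-8-yl)propan-1-ol F2 as a mixture of carbinol epimers. Oxidation of the benzylic carbinol with MnO2 should give the aryl ketone, (2R,3R)-1-[4-(benzyloxy)phenyl]-2-(benzyloxy)-3-[2,4-bis(benzyloxy)-6-hydroxyphenyl]-3-(tetra-O-benzyl-epiafzelechin-8-yl)propan-1-one F3. Reduction with Zn(BH4)2 under chelation by the α-benzyloxy group should give the 1,2-anti alcohol, the (1S,2R,3R)-propan-1-ol F4. Mitsunobu ring closure (PPh3, DIAD) by the phenol with inversion at the benzylic carbon should then give the 2,3-cis flavan. The fallback comes back to the route at 20.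

Step 15. The cation may attack C6 of unit 2 or C6 of unit 3, may alkylate twice, may add from the face cis to its 2-aryl group, or may be lost by elimination and self-condensation. The triflic acid formed may also cleave the existing 4→8 bond. The fallback reverses the order of deprotection and coupling and joins the free phenols under biomimetic conditions, where C8 of the free phloroglucinol ring is the established site of attack and the cation forms reversibly. It sets out from 20 and 21. Hydrogenolysis of 20 over Pd(OH)2/C should give epiafzelechin-(4β→8)-epiafzelechin F5. Reduction of 21 with NaBH4 in ethanol should give (2S,4S)-4',7-dihydroxyflavan-4-ol F6. Condensation of F6 with F5 in dilute aqueous HCl/ethanol at room temperature should give the trimer directly. The fallback comes back to the route at 27.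

**Further compounds**

F1 | step 8 | 4β-(2-ethoxyethoxy)-3,5,7,4'-tetra-O-benzyl-epiafzelechin (3,4-trans) | c1c(OCc9ccccc9)cc(OCc9ccccc9)c2c1O[C@H](c1ccc(OCc9ccccc9)cc1)[C@H](OCc9ccccc9)[C@H]2OCCOCC
F2 | step 11 | (2R,3R)-1-[4-(benzyloxy)phenyl]-2-(benzyloxy)-3-[2,4-bis(benzyloxy)-6-hydroxyphenyl]-3-(3,5,7,4'-tetra-O-benzyl-epiafzelechin-8-yl)propan-1-ol, carbinol epimers | OC(c1ccc(OCc9ccccc9)cc1)[C@H](OCc9ccccc9)[C@H](c1c(O)cc(OCc9ccccc9)cc1OCc9ccccc9)c1c(OCc9ccccc9)cc(OCc9ccccc9)c2c1O[C@H](c1ccc(OCc9ccccc9)cc1)[C@H](OCc9ccccc9)C2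
F3 | step 11 | (2R,3R)-1-[4-(benzyloxy)phenyl]-2-(benzyloxy)-3-[2,4-bis(benzyloxy)-6-hydroxyphenyl]-3-(3,5,7,4'-tetra-O-benzyl-epiafzelechin-8-yl)propan-1-one | O=C(c1ccc(OCc9ccccc9)cc1)[C@H](OCc9ccccc9)[C@H](c1c(O)cc(OCc9ccccc9)cc1OCc9ccccc9)c1c(OCc9ccccc9)cc(OCc9ccccc9)c2c1O[C@H](c1ccc(OCc9ccccc9)cc1)[C@H](OCc9ccccc9)C2
F4 | step 11 | (1S,2R,3R)-1-[4-(benzyloxy)phenyl]-2-(benzyloxy)-3-[2,4-bis(benzyloxy)-6-hydroxyphenyl]-3-(3,5,7,4'-tetra-O-benzyl-epiafzelechin-8-yl)propan-1-ol, 1,2-anti | O[C@@H](c1ccc(OCc9ccccc9)cc1)[C@H](OCc9ccccc9)[C@H](c1c(O)cc(OCc9ccccc9)cc1OCc9ccccc9)c1c(OCc9ccccc9)cc(OCc9ccccc9)c2c1O[C@H](c1ccc(OCc9ccccc9)cc1)[C@H](OCc9ccccc9)C2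
F5 | step 15 | epiafzelechin-(4β→8)-epiafzelechin | c1c(O)cc(O)c2c1O[C@H](c1ccc(O)cc1)[C@H](O)[C@H]2c1c(O)cc(O)c2c1O[C@H](c1ccc(O)cc1)[C@H](O)C2
F6 | step 15 | (2S,4S)-4',7-dihydroxyflavan-4-ol | O[C@H]1C[C@@H](c2ccc(O)cc2)Oc2cc(O)ccc21
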